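**Retrosynthetic overview**
- The pyran ring is opened last: the O–C4 and C15–CH(Ph) bonds come from a Knoevenagel/hetero-Diels–Alder union of a muurolane-type 4(15),5-diene, benzaldehyde and 2,4-diformylphloroglucinol, which sets the spiro and benzylic centres.
- The diene comes from an octalone by methylenation, and the octalone from a cis-fused decalone by Saegusa desaturation.
- Key disconnection: the C1–C2 bond of ring B, formed by a light-driven cyclopropanol ring-opening / 6-exo radical cyclisation / hydrogen-atom-transfer cascade on a preformed ring A; it sets C1 and C10.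
- Ring A: the cyclopropanol comes from a cyclohexenylacetate, made from (S)-cryptone (Mukaiyama–Michael, triflation, methylation); cryptone comes from 3-methylbutanal and butenone (organocatalytic Michael/aldol sets C7).
- Arene: resorcinol → phloroglucinol → dialdehyde. Ring order: ring A, then ring B (radical step), then the pyran ring.

Assumption: terpene carbons are numbered as in cadinane (C1/C6 ring fusion, C4 spiro carbon, C5=C6 alkene, C7 isopropyl-bearing, C10 methyl-bearing, C15 pyran CH2), and the roughly 95% ee set in step 1 is raised to a single enantiomer by recrystallisation of the final product.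

**Route**

Step 1
Reactants: 1 3-methylbutanal; 2 but-3-en-2-one
Product: 4 (4S)-4-(propan-2-yl)cyclohex-2-en-1-one, via keto aldehyde 3 (not isolated)
Conditions: (S)-2-(methoxydiphenylmethyl)pyrrolidine (5 mol%), ethyl 3,4-dihydroxybenzoate (20 mol%), neat, 4 °C; then LiOH (20 mol%), iPrOH, rt
Reagents that add atoms: none
Why: Enamine-catalysed Michael addition of the aldehyde to the enone, in which the diarylmethyl group shields one enamine face so that C7 is formed S, is followed in the same flask by intramolecular aldol condensation of the methyl ketone onto the aldehyde, which does not touch the new stereocentre.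

Step 2
Reactants: 5 methyl acetate
Product: 7 1-methoxy-1-(trimethylsilyloxy)ethene, via lithium enolate 6 (not isolated)
Conditions: LiN(iPr)2, THF, −78 °C; then Me3SiCl, −78 °C to rt; distillation
Reagents that add atoms: chlorotrimethylsilane (C[Si](C)(C)Cl)
Why: Kinetic enolisation of the ester and O-silylation of the lithium enolate give the silyl ketene acetal as a neutral acetate nucleophile; no stereocentre is formed.

Step 3
Reactants: 4 (4S)-4-(propan-2-yl)cyclohex-2-en-1-one; 7 1-methoxy-1-(trimethylsilyloxy)ethene
Product: 9 methyl 2-[(1S,6S)-6-(propan-2-yl)-3-(trifluoromethanesulfonyloxy)cyclohex-2-en-1-yl]acetate, via silyl enol ether 8 (not isolated)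
Conditions: LiClO4 (10 mol%), MeCN, rt; then CsF, PhNTf2, DME, rt
Reagents that add atoms: N-phenylbis(trifluoromethanesulfonimide) (O=S(=O)(N(c1ccccc1)S(=O)(=O)C(F)(F)F)C(F)(F)F)
Why: Mukaiyama–Michael addition occurs anti to the adjacent isopropyl group, setting C6 trans to C7, and the regiodefined silyl enol ether is converted by fluoride-triggered O-triflation into a single enol triflate regioisomer.

Step 4
Reactants: 9 methyl 2-[(1S,6S)-6-(propan-2-yl)-3-(trifluoromethanesulfonyloxy)cyclohex-2-en-1-yl]acetate
Product: 10 methyl 2-[(1S,6S)-3-methyl-6-(propan-2-yl)cyclohex-2-en-1-yl]acetate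
Conditions: MeMgBr (1.5 equiv), Fe(acac)3 (5 mol%), THF/NMP, −30 °C
Reagents that add atoms: methylmagnesium bromide (C[Mg]Br)
Why: Iron-catalysed Kumada-type cross-coupling of the alkenyl triflate is complete within minutes at −30 °C, so the methyl ester survives; no stereocentre is involved.

Step 5
Reactants: 10 methyl 2-[(1S,6S)-3-methyl-6-(propan-2-yl)cyclohex-2-en-1-yl]acetate
Product: 11 1-{[(1S,6S)-3-methyl-6-(propan-2-yl)cyclohex-2-en-1-yl]methyl}cyclopropan-1-ol
Conditions: EtMgBr (3 equiv), Ti(OiPr)4 (20 mol%), THF, 0 °C to rt
Reagents that add atoms: ethylmagnesium bromide (CC[Mg]Br)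
Why: Kulinkovich cyclopropanation, in which the titanacyclopropane made from EtMgBr and Ti(OiPr)4 adds twice to the ester carbonyl, gives the 1-substituted cyclopropanol and leaves the trisubstituted alkene and both stereocentres untouched.

Step 6 (key step)
Reactants: 11 1-{[(1S,6S)-3-methyl-6-(propan-2-yl)cyclohex-2-en-1-yl]methyl}cyclopropan-1-ol
Product: 14 (4aR,5R,8S,8aS)-5-methyl-8-(propan-2-yl)-3,4,4a,5,6,7,8,8a-octahydronaphthalen-2(1H)-one, via keto radical 12 (not isolated), via tertiary radical 13 (not isolated)
Conditions: [Ir(dF(CF3)ppy)2(5,5'-d(CF3)bpy)]PF6 (2 mol%), Bu4N[(BuO)2PO2] (10 mol%), 2,4,6-triisopropylbenzenethiol (5 mol%), PhCF3 (0.01 M), blue LEDs, 25 °C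
Reagents that add atoms: none
Why: Proposed new method: proton-coupled electron transfer from the cyclopropanol O–H to the photoexcited iridium complex and phosphate base gives an alkoxy radical whose strain-driven β-scission delivers the primary β-keto radical 12, which closes ring B by 6-exo-trig attack on the less substituted alkene carbon through a chair transition state on the face syn to the C6 side chain (cis ring fusion, fixing C1), and the tertiary radical 13 then takes a hydrogen atom from the thiol co-catalyst axially, anti to the axial C1–C2 bond, so the C10 methyl ends up equatorial and cis to C2 (fixing C10); the closest known reaction types are the light-driven redox-neutral ring-opening isomerisation of cyclic alcohols with thiol hydrogen-atom transfer and the oxidative ring-opening/cyclisation of cyclopropanols, and the thiol is kept dilute so that cyclisation outruns premature reduction.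

Step 7
Reactants: 14 (4aR,5R,8S,8aS)-5-methyl-8-(propan-2-yl)-3,4,4a,5,6,7,8,8a-octahydronaphthalen-2(1H)-one
Product: 16 (4aR,5R,8S)-5-methyl-8-(propan-2-yl)-4,4a,5,6,7,8-hexahydronaphthalen-2(3H)-one, via silyl enol ether 15 (not isolated)
Conditions: Me3SiCl, NaI, Et3N, MeCN, rt; pentane extraction; then Pd(OAc)2 (10 mol%), O2 (1 atm), DMSO, 40 °C
Reagents that add atoms: none
Why: Equilibrating silylation of a cis-fused 2-decalone favours the enol ether on the ring-fusion side (the pattern known from 5β-3-keto steroids), and Saegusa–Ito oxidation (palladium enolate, β-hydride elimination of the ring-fusion hydrogen, reoxidation by O2) then gives the conjugated enone, removing the C6 stereocentre while C1, C7 and C10 are untouched.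

Step 8
Reactants: 16 (4aR,5R,8S)-5-methyl-8-(propan-2-yl)-4,4a,5,6,7,8-hexahydronaphthalen-2(3H)-one
Product: 17 (1S,4R,4aR)-4-methyl-7-methylidene-1-(propan-2-yl)-1,2,3,4,4a,5,6,7-octahydronaphthalene
Conditions: Cp2TiMe2 (2.5 equiv), toluene, 70 °C, dark
Reagents that add atoms: dimethyltitanocene (C[Ti](C)(C1C=CC=C1)C1C=CC=C1)
Why: Petasis methylenation through thermally generated Cp2Ti=CH2 converts the enone carbonyl into the exocyclic alkene under non-basic conditions, so the γ-stereocentres C1 and C7 cannot epimerise through a dienolate.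

Step 9
Reactants: 18 benzene-1,3-diol
Product: 21 benzene-1,3,5-triol, via bis-silyl ether 19 (not isolated), via aryl boronate 20 (not isolated)
Conditions: (Me3Si)2NH, 80 °C; then HBpin, [Ir(OMe)(cod)]2 (1.5 mol%), dtbpy (3 mol%), hexane, 80 °C; then KHSO5 (as 2KHSO5·KHSO4·K2SO4), acetone/H2O, rt
Reagents that add atoms: potassium peroxymonosulfate ([K+].[O-]S(=O)(=O)OO)
Why: Sterically controlled iridium-catalysed C–H borylation of the transiently silylated 1,3-dioxygenated arene occurs only at C5 (the one C–H flanked by two hydrogens), and oxidation of the aryl boronate with peroxymonosulfate plus aqueous desilylation gives the symmetrical triol.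

Step 10
Reactants: 21 benzene-1,3,5-triol
Product: 23 2,4,6-trihydroxybenzene-1,3-dicarbaldehyde, via bis-iminium salt 22 (not isolated)
Conditions: POCl3 (2.4 equiv), DMF (2.4 equiv), EtOAc, 0 °C to rt; then H2O, 50 °C
Reagents that add atoms: N,N-dimethylformamide (CN(C)C=O); water (O)
Why: Vilsmeier–Haack formylation, in which the chloroiminium ion from DMF and POCl3 substitutes the very electron-rich ring twice (the second iminium group deactivates it enough to stop there), and hydrolysis of the bis-iminium salt releases the dialdehyde.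

Step 11
Reactants: 17 (1S,4R,4aR)-4-methyl-7-methylidene-1-(propan-2-yl)-1,2,3,4,4a,5,6,7-octahydronaphthalene; 24 benzaldehyde; 23 2,4,6-trihydroxybenzene-1,3-dicarbaldehyde
Product: 26 Guajadial C, via quinone methide 25 (not isolated)
Conditions: ethylenediammonium diacetate (10 mol%), THF, 4 Å molecular sieves, 60 °C
Reagents that add atoms: none
Why: Domino Knoevenagel condensation/inverse-electron-demand hetero-Diels–Alder reaction, in which the o-quinone methide 25 adds across the exocyclic C4=C15 bond with oxygen bonding to the more substituted C4 by axial attack on the face anti to H-1 (giving the S spiro centre) and with the C5=C6 vinyl branch endo to the heterodiene so that phenyl ends up cis to it (giving the R benzylic centre).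

**Compound list**

1 | 3-methylbutanal | CC(C)CC=O | starting material
2 | but-3-en-2-one | CC(=O)C=C | starting material
3 | (2S)-5-oxo-2-(propan-2-yl)hexanal | CC(C)[C@@H](C=O)CCC(C)=O | intermediate (not isolated)
4 | (4S)-4-(propan-2-yl)cyclohex-2-en-1-one, (S)-cryptone | CC(C)[C@@H]1CCC(=O)C=C1 | intermediate
5 | methyl acetate | COC(C)=O | starting material
6 | lithium 1-methoxyethen-1-olate | [Li+].[O-]C(=C)OC | intermediate (not isolated)
7 | 1-methoxy-1-(trimethylsilyloxy)ethene | COC(=C)O[Si](C)(C)C | intermediate
8 | methyl 2-[(1S,6S)-6-(propan-2-yl)-3-(trimethylsilyloxy)cyclohex-2-en-1-yl]acetate | CC(C)[C@@H]1CCC(O[Si](C)(C)C)=C[C@H]1CC(=O)OC | intermediate (not isolated)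
9 | methyl 2-[(1S,6S)-6-(propan-2-yl)-3-(trifluoromethanesulfonyloxy)cyclohex-2-en-1-yl]acetate | CC(C)[C@@H]1CCC(OS(=O)(=O)C(F)(F)F)=C[C@H]1CC(=O)OC | intermediate
10 | methyl 2-[(1S,6S)-3-methyl-6-(propan-2-yl)cyclohex-2-en-1-yl]acetate | CC(C)[C@@H]1CCC(C)=C[C@H]1CC(=O)OC | intermediate
11 | 1-{[(1S,6S)-3-methyl-6-(propan-2-yl)cyclohex-2-en-1-yl]methyl}cyclopropan-1-ol | CC(C)[C@@H]1CCC(C)=C[C@H]1CC1(O)CC1 | intermediate
12 | 4-[(1S,6S)-3-methyl-6-(propan-2-yl)cyclohex-2-en-1-yl]-3-oxobutyl radical | CC(C)[C@@H]1CCC(C)=C[C@H]1CC(=O)C[CH2] | intermediate (not isolated)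
13 | tertiary radical: 14 lacking the hydrogen at C-5, cis-fused, other centres as in 14 | CC(C)[C@@H]1CC[C](C)[C@H]2CCC(=O)C[C@@H]12 | intermediate (not isolated)
14 | (4aR,5R,8S,8aS)-5-methyl-8-(propan-2-yl)-3,4,4a,5,6,7,8,8a-octahydronaphthalen-2(1H)-one | CC(C)[C@@H]1CC[C@@H](C)[C@H]2CCC(=O)C[C@@H]12 | intermediate
15 | trimethylsilyl enol ether of 14 with the double bond between C-1 and C-2 (ring-fusion side) | CC(C)[C@@H]1CC[C@@H](C)[C@H]2CCC(O[Si](C)(C)C)=C[C@@H]12 | intermediate (not isolated)
16 | (4aR,5R,8S)-5-methyl-8-(propan-2-yl)-4,4a,5,6,7,8-hexahydronaphthalen-2(3H)-one | CC(C)[C@@H]1CC[C@@H](C)[C@H]2CCC(=O)C=C12 | intermediate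
17 | (1S,4R,4aR)-4-methyl-7-methylidene-1-(propan-2-yl)-1,2,3,4,4a,5,6,7-octahydronaphthalene | CC(C)[C@@H]1CC[C@@H](C)[C@H]2CCC(=C)C=C12 | intermediate
18 | benzene-1,3-diol (resorcinol) | Oc1cccc(O)c1 | starting material
19 | 1,3-bis(trimethylsilyloxy)benzene | C[Si](C)(C)Oc1cccc(O[Si](C)(C)C)c1 | intermediate (not isolated)
20 | 2-[3,5-bis(trimethylsilyloxy)phenyl]-4,4,5,5-tetramethyl-1,3,2-dioxaborolane | C[Si](C)(C)Oc1cc(O[Si](C)(C)C)cc(c1)B1OC(C)(C)C(C)(C)O1 | intermediate (not isolated)
21 | benzene-1,3,5-triol (phloroglucinol) | Oc1cc(O)cc(O)c1 | intermediate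
22 | bis(N,N-dimethyliminium) dichloride of 23 | C[N+](C)=Cc1c(O)cc(O)c(C=[N+](C)C)c1O.[Cl-].[Cl-] | intermediate (not isolated)
23 | 2,4,6-trihydroxybenzene-1,3-dicarbaldehyde | O=Cc1c(O)cc(O)c(C=O)c1O | intermediate
24 | benzaldehyde | O=Cc1ccccc1 | starting material
25 | o-quinone methide: 5-benzylidene-2,4-dihydroxy-6-oxocyclohexa-1,3-diene-1,3-dicarbaldehyde, phenyl anti to the ring carbonyl | O=CC1=C(O)C(C=O)=C(O)/C(=C\c2ccccc2)C1=O | intermediate (not isolated)
26 | Guajadial C (cadinane numbering: C1 R, C4 spiro S, C7 S, C10 R; benzylic carbon R) | CC(C)[C@@H]1CC[C@@H](C)[C@H]2CC[C@@]3(C=C12)C[C@H](c1ccccc1)c1c(O)c(C=O)c(O)c(C=O)c1O3 | target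

**Step count and risks**

Total step count: 11. Longest linear sequence: 8 steps (steps 1, 3, 4, 5, 6, 7, 8, 11).

The three steps most likely to fail:

First, step 6. The primary radical 12 may be reduced by the thiol before it cyclises, or may abstract the allylic hydrogen at C6 by a 1,5-shift; either path gives the uncyclised ethyl ketone. If that dominates, ring B is built by cycloaddition instead. The fallback sets out from 4. Butenone 2 is silylated (TBSOTf, Et3N) to the silyloxydiene 2-(tert-butyldimethylsilyloxy)buta-1,3-diene F1. A Tf2NH-catalysed Diels–Alder (stepwise double Michael) reaction of 4 with F1 in CH2Cl2 at −78 °C, anti to the isopropyl group, gives the cis-fused silyl enol ether ketone F2. Methylenation of the C10 carbonyl with Cp2TiMe2 gives the exocyclic alkene F3. Bu4NF/AcOH frees the ring B carbonyl to give the methylene ketone F4. Hydrogen-atom-transfer hydrogenation of the 1,1-disubstituted alkene (Mn(dpm)3, PhSiH3, tBuOOH, iPrOH) passes through the same tertiary radical 13, so the methyl again becomes equatorial, and the fallback comes back to the route at 14.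

Second, step 7. If equilibrating silylation does not favour the ring-fusion side strongly enough, the Saegusa step gives the regioisomeric enone. The fallback sets out from 14 and uses halogenation/elimination. PhNMe3Br3 in THF at 0 °C brominates through the same ring-fusion-side enol to give the α-bromo ketone F5. Li2CO3/LiBr in DMF at 110 °C then eliminates HBr across C5–C6, and the fallback comes back to the route at 16. Any regioisomeric enone is returned to 14 by conjugate reduction.

Third, step 11. Up to four diastereomers can form (two faces, endo or exo), and the diene may isomerise under warm, weakly acidic conditions. The fallback generates the quinone methide oxidatively at low temperature. It sets out from 23 and 24: proline-catalysed reductive benzylation with Hantzsch ester in CH2Cl2 gives 5-benzyl-2,4,6-trihydroxybenzene-1,3-dicarbaldehyde F6. Oxidation of F6 with Ag2O in CH2Cl2 at 0 °C in the presence of 17 forms 25 under neutral conditions, where the kinetic endo/axial pathway is best expressed, and the fallback comes back to the route at 25 and so to 26.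

**Further compounds**

F1 | step 6 | 2-(tert-butyldimethylsilyloxy)buta-1,3-diene | C=CC(=C)O[Si](C)(C)C(C)(C)C
F2 | step 6 | cis-fused silyl enol ether ketone (Diels–Alder adduct of 4 and F1, new bonds anti to the isopropyl group) | CC(C)[C@@H]1CCC(=O)[C@H]2CC=C(O[Si](C)(C)C(C)(C)C)C[C@@H]12
F3 | step 6 | exocyclic alkene (F2 with C10 methylidene in place of the carbonyl) | CC(C)[C@@H]1CCC(=C)[C@H]2CC=C(O[Si](C)(C)C(C)(C)C)C[C@@H]12
F4 | step 6 | methylene ketone (cis-fused; 14 with C10 methylidene in place of methyl and hydrogen) | CC(C)[C@@H]1CCC(=C)[C@H]2CCC(=O)C[C@@H]12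
F5 | step 7 | α-bromo ketone (1-bromo derivative of 14, both epimers at the bromide carbon) | CC(C)[C@@H]1CC[C@@H](C)[C@H]2CCC(=O)C(Br)[C@@H]12
F6 | step 11 | 5-benzyl-2,4,6-trihydroxybenzene-1,3-dicarbaldehyde | O=Cc1c(O)c(Cc2ccccc2)c(O)c(C=O)c1O
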